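**Retrosynthetic overview**
- Marchantin G (23) ⇐ O-demethylation ⇐ trimethyl ether 22 ⇐ Markovnikov hydration of the 18-membered diarylalkyne 21 (the carbonyl ends next to the donor ring B).
- 21 ⇐ one-carbon ring expansion of the 17-membered ansa-diaryl ketone 18 by an alkylidene-carbene 1,2-aryl shift (both possible migrations give the same alkyne).
- 18 ⇐ ring closure of 16 by hydroboration/B-alkyl Suzuki coupling (CH2CH2 bridge) ⇐ Wittig ⇐ keto aldehyde 15 ⇐ carbonylative Suzuki coupling of iodide 6, CO and boronate 14.
- 6 ⇐ SNAr of 3-iodophenol on 2-fluoro-3-methoxybenzaldehyde (from 2-fluorophenol); 14 ⇐ C–H borylation of diaryl ether 13 (from catechol and 1-bromo-4-iodobenzene).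
- Rings: A = para-phenylene, B = catechol ring, C = meta-phenylene, D = ring with the lone OH. All four are bought; the macrocycle is closed as a 17-ring (step 9) and expanded to the 18-ring (step 10).

Assumption: the SMILES carries no stereodescriptor and the macrocycle is conformationally mobile, so the target is treated as achiral and no stereocentre has to be set.

**Route**

Step 1
Reactants: 1 2-fluorophenol
Product: 2 2-fluoroanisole
Conditions: MeI, K2CO3, acetone, reflux
Reagents that add atoms: iodomethane CI
Why: Williamson O-methylation masks the ring D phenol as a methyl ether that survives the organolithium, SNAr and palladium steps.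

Step 2
Reactants: 2 2-fluoroanisole
Product: 4 2-fluoro-3-methoxybenzaldehyde, via aryllithium 3 (not isolated)
Conditions: n-BuLi, PMDTA (N,N,N′,N″,N″-pentamethyldiethylenetriamine), THF, −78 °C; then DMF, −78 °C to rt; H2O
Reagents that add atoms: N,N-dimethylformamide CN(C)C=O (formyl group); n-butyllithium [Li]CCCC (lithium of 3 only)
Why: Directed ortho-metalation at the C–H next to fluorine (the PMDTA-bound base follows acidity, not OMe coordination) and formylation with DMF.

Step 3
Reactants: 4 2-fluoro-3-methoxybenzaldehyde; 5 3-iodophenol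
Product: 6 2-(3-iodophenoxy)-3-methoxybenzaldehyde
Conditions: K2CO3, DMAc, 120 °C
Reagents that add atoms: none
Why: SNAr of the fluoride activated by the ortho formyl group builds the hindered ring C–O–ring D ether while the unactivated C–I bond stays intact.

Step 4
Reactants: 7 catechol
Product: 8 veratrole (1,2-dimethoxybenzene)
Conditions: MeI (2.6 equiv), K2CO3, acetone, reflux
Reagents that add atoms: iodomethane CI
Why: Double Williamson O-methylation protects the catechol, makes it a substrate for ortho-lithiation, and the OMe groups later shield their ortho C–H bonds in the borylation.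

Step 5
Reactants: 8 veratrole
Product: 11 2,3-dimethoxyphenol, via aryllithium 9 (not isolated), via boronate ester 10 (not isolated)
Conditions: n-BuLi, TMEDA, THF, 0 °C to rt; B(OMe)3, −78 °C to rt; then 30 % H2O2, 0 °C to rt
Reagents that add atoms: hydrogen peroxide OO (phenol oxygen); trimethyl borate COB(OC)OC (boron and methoxy groups of 10 only); n-butyllithium [Li]CCCC (lithium of 9 only)
Why: Directed ortho-metalation next to a methoxy group, borylation of the aryllithium and peroxide oxidation of the C–B bond give the third ring B oxygen.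

Step 6
Reactants: 11 2,3-dimethoxyphenol; 12 1-bromo-4-iodobenzene
Product: 13 1-(4-bromophenoxy)-2,3-dimethoxybenzene
Conditions: CuI (10 mol %), picolinic acid (20 mol %), K3PO4, DMSO, 80 °C
Reagents that add atoms: none
Why: Ullmann-type C–O coupling reacts at the C–I bond of 12 well before the C–Br bond, so the bromide is kept for the ring closure.

Step 7
Reactants: 13 1-(4-bromophenoxy)-2,3-dimethoxybenzene; 6 2-(3-iodophenoxy)-3-methoxybenzaldehyde
Product: 15 2-{3-[3-(4-bromophenoxy)-4,5-dimethoxybenzoyl]phenoxy}-3-methoxybenzaldehyde, via aryl pinacolboronate 14 (not isolated)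
Conditions: [Ir(OMe)(cod)]2 (1.5 mol %), dtbpy (4,4′-di-tert-butyl-2,2′-bipyridine, 3 mol %), B2pin2 (0.6 equiv), THF, 80 °C; evaporate; then 6 (1.0 equiv), PdCl2(PPh3)2 (3 mol %), K2CO3, H2O (5 equiv), anisole, CO (1 atm), 80 °C
Reagents that add atoms: carbon monoxide [C-]#[O+] (ketone C=O); bis(pinacolato)diboron CC1(C)OB(OC1(C)C)B1OC(C)(C)C(C)(C)O1 (boryl group of 14 only)
Why: Sterically controlled iridium-catalysed C–H borylation takes the only ring B C–H without an ortho substituent, and the crude boronate enters a three-component carbonylative Suzuki–Miyaura coupling at the aryl iodide, with the aryl bromide and the aldehyde as spectators.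

Step 8
Reactants: 15 2-{3-[3-(4-bromophenoxy)-4,5-dimethoxybenzoyl]phenoxy}-3-methoxybenzaldehyde
Product: 16 [3-(4-bromophenoxy)-4,5-dimethoxyphenyl][3-(2-ethenyl-6-methoxyphenoxy)phenyl]methanone
Conditions: Ph3PCH3Br (1.1 equiv), KOtBu (1.05 equiv), THF, 0 °C; then 15, −78 °C to 0 °C
Reagents that add atoms: methyltriphenylphosphonium bromide C[P+](c1ccccc1)(c1ccccc1)c1ccccc1.[Br-] (the CH2 carbon)
Why: Wittig methylenation is chemoselective because the aldehyde reacts far faster than the conjugated, hindered diaryl ketone at low temperature with one equivalent of ylide.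

Step 9
Reactants: 16 [3-(4-bromophenoxy)-4,5-dimethoxyphenyl][3-(2-ethenyl-6-methoxyphenoxy)phenyl]methanone
Product: 18 17-membered macrocyclic diaryl ketone, via B-alkyl-9-BBN 17 (not isolated)
Conditions: 9-BBN (1.2 equiv), THF, 0 °C to rt; then syringe-pump addition to PdCl2(dppf) (10 mol %), Cs2CO3, DMF/H2O, 60 °C, 2 mM
Reagents that add atoms: 9-borabicyclo[3.3.1]nonane B1C2CCCC1CCC2 (boron bicycle of 17 only; 18 keeps only its hydrogen)
Why: Anti-Markovnikov hydroboration of the styrene followed by an intramolecular B-alkyl Suzuki–Miyaura coupling with the ring A bromide forms the CH2CH2 bridge and closes the 17-membered ring under high dilution.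

Step 10
Reactants: 18 17-membered macrocyclic diaryl ketone
Product: 21 18-membered macrocyclic diarylalkyne, via diazoalkene 19 (not isolated), via alkylidene carbene 20 (not isolated)
Conditions: TMSCHN2 (1.5 equiv), n-BuLi (1.4 equiv), THF, −78 °C; then 18, −78 °C to rt, 50 °C, 1 h; H2O
Reagents that add atoms: trimethylsilyldiazomethane C[Si](C)(C)C=[N+]=[N-] (the new ring carbon; also the N2 unit of 19)
Why: Proposed new method: a ring-expanding Colvin rearrangement of a macrocyclic ansa-diaryl ketone, in which lithiated trimethylsilyldiazomethane adds to the C=O of 18, Peterson-type loss of Me3SiOLi gives diazoalkene 19, loss of N2 gives alkylidene carbene 20 and a 1,2-aryl shift (ring B or ring C, both leading to the same product) moves the exocyclic carbon into the ring to turn the 17-membered ketone into the 18-membered alkyne; the closest known reaction type is the Colvin/Seyferth–Gilbert conversion of open-chain diaryl ketones into diarylalkynes (Fritsch–Buttenberg–Wiechell-type shift), which to my knowledge has not been shown as a ring expansion of a macrocyclic cyclophane ketone.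

Step 11
Reactants: 21 18-membered macrocyclic diarylalkyne
Product: 22 tri-O-methylmarchantin G
Conditions: TfOH (20 mol %), H2O (3 equiv), CF3CH2OH, 60 °C
Reagents that add atoms: water O
Why: Brønsted-acid Markovnikov hydration protonates the alkyne carbon next to ring C because the positive charge is then conjugated with the para-alkoxy group of ring B (ring C has only a meta-aryloxy group), so water adds next to ring B and tautomerisation gives the ring B aryl ketone with the CH2 on ring C.

Step 12
Reactants: 22 tri-O-methylmarchantin G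
Product: 23 marchantin G
Conditions: BBr3 (8 equiv), CH2Cl2, −78 °C to rt; then ice/H2O
Reagents that add atoms: none
Why: Lewis-acid O-demethylation with BBr3 cleaves the three aryl methyl ethers and leaves the diaryl ethers and the ketone untouched.

**Compound list**

1 | 2-fluorophenol | Oc1ccccc1F | starting material
2 | 2-fluoroanisole | COc1ccccc1F | intermediate
3 | (2-fluoro-3-methoxyphenyl)lithium (not isolated) | COc1cccc([Li])c1F | intermediate
4 | 2-fluoro-3-methoxybenzaldehyde | COc1cccc(C=O)c1F | intermediate
5 | 3-iodophenol | Oc1cccc(I)c1 | starting material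
6 | 2-(3-iodophenoxy)-3-methoxybenzaldehyde | COc1cccc(C=O)c1Oc1cccc(I)c1 | intermediate
7 | catechol | Oc1ccccc1O | starting material
8 | veratrole (1,2-dimethoxybenzene) | COc1ccccc1OC | intermediate
9 | (2,3-dimethoxyphenyl)lithium (not isolated) | COc1cccc([Li])c1OC | intermediate
10 | dimethyl (2,3-dimethoxyphenyl)boronate (not isolated) | COB(OC)c1cccc(OC)c1OC | intermediate
11 | 2,3-dimethoxyphenol | COc1cccc(O)c1OC | intermediate
12 | 1-bromo-4-iodobenzene | Brc1ccc(I)cc1 | starting material
13 | 1-(4-bromophenoxy)-2,3-dimethoxybenzene | COc1cccc(Oc2ccc(Br)cc2)c1OC | intermediate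
14 | 2-[3-(4-bromophenoxy)-4,5-dimethoxyphenyl]-4,4,5,5-tetramethyl-1,3,2-dioxaborolane (not isolated) | COc1cc(cc(Oc2ccc(Br)cc2)c1OC)B1OC(C)(C)C(C)(C)O1 | intermediate
15 | 2-{3-[3-(4-bromophenoxy)-4,5-dimethoxybenzoyl]phenoxy}-3-methoxybenzaldehyde | COc1cccc(C=O)c1Oc1cccc(c1)C(=O)c1cc(OC)c(OC)c(Oc2ccc(Br)cc2)c1 | intermediate
16 | [3-(4-bromophenoxy)-4,5-dimethoxyphenyl][3-(2-ethenyl-6-methoxyphenoxy)phenyl]methanone | COc1cccc(C=C)c1Oc1cccc(c1)C(=O)c1cc(OC)c(OC)c(Oc2ccc(Br)cc2)c1 | intermediate
17 | [3-(4-bromophenoxy)-4,5-dimethoxyphenyl](3-{2-[2-(9-borabicyclo[3.3.1]nonan-9-yl)ethyl]-6-methoxyphenoxy}phenyl)methanone (not isolated) | COc1cccc(CCB2C3CCCC2CCC3)c1Oc1cccc(c1)C(=O)c1cc(OC)c(OC)c(Oc2ccc(Br)cc2)c1 | intermediate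
18 | 17-membered macrocyclic diaryl ketone (ring A–O–ring B–C(=O)–ring C–O–ring D–CH2CH2–ring A; one OMe on ring D, two OMe on ring B) | COc1cccc2c1Oc1cccc(c1)C(=O)c1cc(OC)c(OC)c(c1)Oc1ccc(CC2)cc1 | intermediate
19 | diazoalkene from 18 (C=O replaced by C=C=N2; not isolated) | COc1cccc2c1Oc1cccc(c1)C(=C=[N+]=[N-])c1cc(OC)c(OC)c(c1)Oc1ccc(CC2)cc1 | intermediate
20 | alkylidene carbene from 19 (not isolated) | COc1cccc2c1Oc1cccc(c1)C(=[C])c1cc(OC)c(OC)c(c1)Oc1ccc(CC2)cc1 | intermediate
21 | 18-membered macrocyclic diarylalkyne (ring B–C≡C–ring C; three OMe) | COc1cccc2c1Oc1cccc(c1)C#Cc1cc(OC)c(OC)c(c1)Oc1ccc(CC2)cc1 | intermediate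
22 | tri-O-methylmarchantin G | COc1cccc2c1Oc1cccc(c1)CC(=O)c1cc(OC)c(OC)c(c1)Oc1ccc(CC2)cc1 | intermediate
23 | marchantin G | Oc1cccc2c1Oc1cccc(c1)CC(=O)c1cc(O)c(O)c(c1)Oc1ccc(CC2)cc1 | target

**Totals and risks**

Total step count: 12. Longest linear sequence: 9 steps (steps 4–12 from catechol; the 2-fluorophenol branch, steps 1–3 then 7–12, is equally long).

The three steps most likely to fail:

Step 10, the proposed ring expansion. The addition to the ansa-ketone may be slow, and the carbene could be diverted (C–H insertion, dimerisation) if the shift into the 18-ring is retarded. The fallback uses known chemistry, sets out from 16 and comes back at 21. The Colvin rearrangement is run on the open-chain ketone 16 (TMSCHN2/n-BuLi, THF, −78 °C to rt), where it is established for diaryl ketones. It passes through the open-chain diazoalkene F2 and the alkylidene carbene F3 and gives the open-chain diarylalkyne F4. The vinyl group of F4 is hydroborated with 9-BBN to the alkylborane F5, and the 18-membered ring is closed directly by the B-alkyl Suzuki coupling (PdCl2(dppf), Cs2CO3, DMF/H2O, 60 °C, 2 mM) to give 21.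

Step 9, the macrocyclisation. 9-BBN may reduce the diaryl ketone in competition with the styrene hydroboration, and the 17-membered closure may give oligomers. The fallback sets out from 16 and comes back at 18. The ring is closed by an intramolecular Mizoroki–Heck reaction of the aryl bromide with the styrene (Pd(OAc)2, P(o-tol)3, K2CO3, DMF, 100 °C, 2 mM) to give the macrocyclic (E)-stilbene ketone F1. Its C=C bond is then saturated with H2 and RhCl(PPh3)3 (benzene/EtOH, rt), which leaves the diaryl ketone alone, to give 18.

Step 11, the hydration regiochemistry. It rests on the donor strength of a para-methoxy group that is flanked by two ortho substituents; I estimate at least 10:1 from substituent constants, but a mixture of the two ketones is possible. The fallback sets out from 21 and comes back at 23. The methyl ethers are cleaved first with BBr3 (CH2Cl2, −78 °C to 0 °C), as is done for methoxy-substituted diarylalkynes, to give the triphenol alkyne F6. Hydration under the same acid conditions (TfOH, H2O, CF3CH2OH) is then steered by the free para-hydroxyl of ring B and gives 23 directly.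

**Further compounds**

F1 | step 9 | macrocyclic (E)-stilbene ketone (18 with CH=CH in place of CH2CH2) | COc1cccc5c1Oc1cccc(c1)C(=O)c1cc(OC)c(OC)c(c1)Oc1ccc(cc1)/C=C/5
F2 | step 10 | open-chain diazoalkene from 16 | COc1cccc(C=C)c1Oc1cccc(c1)C(=C=[N+]=[N-])c1cc(OC)c(OC)c(Oc2ccc(Br)cc2)c1
F3 | step 10 | open-chain alkylidene carbene | COc1cccc(C=C)c1Oc1cccc(c1)C(=[C])c1cc(OC)c(OC)c(Oc2ccc(Br)cc2)c1
F4 | step 10 | open-chain diarylalkyne (1-(4-bromophenoxy)-2,3-dimethoxy-5-{[3-(2-ethenyl-6-methoxyphenoxy)phenyl]ethynyl}benzene) | COc1cccc(C=C)c1Oc1cccc(c1)C#Cc1cc(OC)c(OC)c(Oc2ccc(Br)cc2)c1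
F5 | step 10 | B-alkyl-9-BBN adduct of F4 | COc1cccc(CCB2C3CCCC2CCC3)c1Oc1cccc(c1)C#Cc1cc(OC)c(OC)c(Oc2ccc(Br)cc2)c1
F6 | step 11 | triphenol macrocyclic diarylalkyne (21 with three OH in place of OMe) | Oc1cccc2c1Oc1cccc(c1)C#Cc1cc(O)c(O)c(c1)Oc1ccc(CC2)cc1
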